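**Remarks on the chemistry.** In rings A and C the bridge-bearing carbon is called C1, followed by C2 (OH), C3 (butanoyl), C4 (OCH3), C5 (CH3) and C6 (OH). Compound 11 is racemic and its stereocentre is erased in step 7. Compound 12 is drawn as its enol. The bis compounds 14–16 and 20 are drawn with both arms at the same stage although the arms react independently. Commercial (S)-2-methylbutanoic acid 23 of high enantiomeric purity is assumed.

## Analysis of the target

Agrimol B (25) is a linear trimer of acylphloroglucinols: three hexasubstituted benzene rings (A, B, C) joined by two CH2 bridges, with no fused or heterocyclic ring. Rings A and C are constitutionally identical, with the substituents at C1–C6 as defined above. Ring B is a phloroglucinol whose two bridge carbons flank one hydroxylated carbon and whose remaining carbon carries the (S)-2-methylbutanoyl group. The only stereocentre is C2 of that acyl chain. It has no partner to relate to and can be lost only by enolisation of the aryl ketone, so it is best taken from the chiral pool and kept away from strong base and hot acid. Sensitive features are the seven free phenols (air oxidation) and the diarylmethane bridges between electron-rich rings, which can cleave and scramble by retro-Friedel–Crafts or quinone-methide pathways once the phenols are free. The methyl ether ortho to a ketone is also at risk from strong Lewis acids. The difficulty is regiochemical: every ring position is substituted, exactly one of three oxygenated carbons of each outer ring must be a methyl ether, and joining three monomers with a methylene donor gives statistical mixtures. The strategy rests on the outer-ring pattern: C1 is flanked by the oxygenated carbons C2 and C6, and the C-methyl carbon C5 is adjacent to the O-methyl carbon C4. An alkynyl silyl ether (C1 and C6 with its oxygen) and the cyclobutenone 13 (C2, C3, C4, C5) deliver this pattern with fixed regiochemistry.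

## Retrosynthetic reasoning

**Benzyl ethers on ring B (25 ⇒ 24).** No skeletal bond is cut in the last retrosynthetic step; the three ring B hydroxyls are masked as benzyl ethers. Hydrogenolysis is neutral, so the free heptaphenol with its labile bridges and enolisable stereocentre is formed without acid or base. The same ethers tolerate the strong bases and the heat used earlier.

**Ring B acyl bond (24 ⇒ 22 + 23).** The bond between ring B and the carbonyl carbon of the 2-methylbutanoyl group is cut. This brings the stereocentre in two steps from the end, from the chiral-pool acid 23, after every organolithium and fluoride step. In 22 the carbon concerned is the only unsubstituted position on an electron-rich ring, so a Friedel–Crafts acylation has no regiochemical choice. The forward step must substitute a carbon flanked by two benzyloxy groups without enolising the acyl donor.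

**Outer acyl bonds (22 ⇒ 21 ⇒ 17, by way of 19 and 18).** The aryl–butanoyl bonds at C3 of rings A and C are cut. In 17 this carbon is the one ring CH, ortho to the free phenol at C2. Ring B of 17 also holds a nucleophilic CH, so an intermolecular acylation or a Lewis-acid Fries rearrangement could place butanoyl on the wrong ring and would endanger the benzyl ethers. The cut is therefore made through an intramolecular O-to-C shift. The phenol directs iodine to C3 (18), carries the butanoyl group as its ester (19), and halogen–lithium exchange hands the acyl group to the neighbouring carbon (21). The silyl ethers are removed (22) before the stereocentre exists.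

**Both outer rings (17 ⇒ 8 + two molecules of 13).** This is the central cut. In each outer ring the bonds C1–C2 and C5–C6 are broken. That leaves a two-carbon unit (C1, C6) carrying the bridge carbon and one oxygen, and a four-carbon unit (C2–C3–C4–C5) carrying the second oxygen, the CH, the methoxy and the methyl group. These are the alkynyl silyl ether arms of 8 and the cyclobutenone 13. Cutting inside the outer rings, not at the bridges, keeps both CH2 groups attached to ring B from the start, so no statistical union of three phenols arises. The position of the cut follows the polarity of the partners: the alkyne carbon remote from oxygen is nucleophilic and the ketene carbon released from 13 is electrophilic. The forward reaction must form four C–C bonds and two benzene rings in one thermal operation and leave one phenol per ring free next to the remaining CH.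

**The bis(siloxyalkyne) (8 ⇒ 6 ⇒ 5 ⇒ 4 ⇒ 3 ⇒ 1).** Each C≡C–O unit is traced to an ester carbonyl plus one added carbon (ynolate 7 by carbenoid rearrangement, then silylation on oxygen). The arylacetic ester arms of 6 come from the formyl groups of 4 by one-carbon homologation through the ketene dithioacetal 5. The formyl carbons, which become the bridge carbons of 25, are placed on 1 by twofold formylation (3 via 2), and the phenols are then benzylated (4). Formylation precedes benzylation because the free triol is reactive enough to take two formyl groups and each formyl group slows the next substitution.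

**The cyclobutenone (13 ⇒ 12 ⇒ 11 ⇒ 9 + 10).** Compound 13 is the methyl enol ether of dione 12. A direct cycloaddition of the ketene from 9 with 10 cannot give 13. The nucleophilic alkyne carbon is the unsubstituted one, so the methyl group ends on the saturated ring carbon and the ether is an ethyl ether (11). Hydrolysis of 11 to 12 removes both differences, and O-methylation of the symmetric enolate of 12 can give only 13.

## Alternatives that were turned down

**Alternative 1:** An outer ring is cut between the bridge carbon and the hydroxylated carbon next to C-methyl and traced to an acyclic chain in which one carbonyl is masked as a methyl enol ether. In the forward key step methoxide forms the malonyl carbanion, which attacks the conjugated ester carbonyl in a Dieckmann closure; loss of methoxide and enolisation give methyl 3-butanoyl-2,6-dihydroxy-4-methoxy-5-methylbenzoate A1.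
- In its favour: butanoyl, methyl and methoxy groups are all in place when the ring closes, and the position of the ether is fixed because it is the masked carbonyl.
- Against: the electrophile is a β-methoxy acrylate, a donor-deactivated ester that must hold the Z geometry to be reached. The chain also contains a methine flanked by three carbonyl-level carbons, which is deprotonated first and lowers the reactivity of the chain.
- A1 carries an ester on the future bridge carbon, so saponification and decarboxylation must follow. Two such rings must then be joined to a ring B unit with a methylene donor, where homo-coupling and bridge scrambling compete.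
- On placing the outer acyl group it is stronger than the chosen route, which needs four operations after ring formation. The chosen route offers bridges of fixed connectivity made before the outer rings exist, and two rings closed in one step.

**Alternative 2:** Ring B is cut at one ring C–C bond and traced to a chiral pyrone. A magnesium alkoxide opens the pyrone and the side-chain methylene between two ketones attacks the ester carbonyl, giving (2S)-2-methyl-1-(2,4,6-trihydroxyphenyl)butan-1-one A2.
- In its favour: it is biomimetic, the stereocentre is handled on a small molecule, and no late acylation at a crowded ring B position is needed. On that point it is stronger than step 14 here.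
- Against: the stereocentre sits α to a ketone of a polycarbonyl chain under alkoxide for the whole cyclisation, so enolisation threatens the configuration.
- A2 should also be reachable by one Friedel–Crafts acylation of 1 with an activated form of 23, so building ring B from a chain buys nothing.
- It leaves both outer rings and both bridges unsolved. The chosen route addresses exactly those and offers chiral-pool introduction of the stereocentre in the penultimate step.

**Alternative 3:** An outer ring is cut between the acyl-bearing and methoxy-bearing carbons and traced to a methoxypyranone with a β-keto side chain. Catalytic methoxide opens the pyranone at its methoxy-bearing C2, and the side-chain carbanion closes onto the same carbon, trading ring oxygen for carbon to give 1-(4,6-dihydroxy-2-methoxy-3-methylphenyl)butan-1-one A3.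
- In its favour: it is an isomerisation under catalytic base, A3 carries every substituent of an outer ring, and its single free CH is the future bridge position. For the outer ring alone it is shorter than the chosen route.
- Against: the pyranone needs several steps with its own O-methylation regiochemistry (2-methoxy-4-pyranone versus 4-methoxy-2-pyranone), and the carbanion can also attack the ring carbonyl.
- The main objection is what follows: two molecules of A3 must be joined to ring B through CH2 units, with self-coupling of A3, over-alkylation of ring B and base-induced scrambling as competing processes.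
- The chosen route avoids this by carrying the bridge carbons on ring B from step 1. A3 combined with a preformed ring B bis-electrophile is retained as the fallback for the key step.

Key step: step 9

## Route

Step 1
Reactants: 1 phloroglucinol (benzene-1,3,5-triol)
Product: 3 2,4,6-trihydroxybenzene-1,3-dicarbaldehyde, via bis(iminium) dichloride 2 (not isolated)
Conditions: POCl3 (2.2 equiv), DMF, 1,4-dioxane, 0 °C → rt; then H2O, rt
Reagents that add atoms: N,N-dimethylformamide (CN(C)C=O); water (O)
Why: Vilsmeier–Haack formylation: the chloroiminium ion substitutes the triol twice, each carbon still being activated by three hydroxyls, and the limited stoichiometry together with the deactivating iminium groups should stop the sequence before the third position reacts; water hydrolyses 2 to the dialdehyde.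

Step 2
Reactants: 3 2,4,6-trihydroxybenzene-1,3-dicarbaldehyde
Product: 4 2,4,6-tris(benzyloxy)benzene-1,3-dicarbaldehyde
Conditions: BnBr (3.6 equiv), K2CO3, DMF, 60 °C
Reagents that add atoms: benzyl bromide (BrCc1ccccc1)
Why: Williamson ether synthesis; the two formyl groups make the ring a poor carbon nucleophile, so the phenoxides should alkylate on oxygen, and warming is needed only because all three hydroxyls are hydrogen-bonded to a formyl group.

Step 3
Reactants: 4 2,4,6-tris(benzyloxy)benzene-1,3-dicarbaldehyde
Product: 5 2,2'-{[2,4,6-tris(benzyloxy)-1,3-phenylene]dimethanylylidene}bis(1,3-dithiane)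
Conditions: 2-(trimethylsilyl)-1,3-dithiane, n-BuLi, THF, −30 → 0 °C; then 4, −78 °C → rt
Reagents that add atoms: 2-(trimethylsilyl)-1,3-dithiane (C[Si](C)(C)C1SCCCS1)
Why: Peterson olefination: the lithiated silyl dithiane adds to each non-enolisable aldehyde and the β-silyl alkoxide eliminates silanolate to give the ketene dithioacetal, a masked carboxyl group one carbon beyond the former formyl carbon.

Step 4
Reactants: 5 2,2'-{[2,4,6-tris(benzyloxy)-1,3-phenylene]dimethanylylidene}bis(1,3-dithiane)
Product: 6 dimethyl 2,2'-[2,4,6-tris(benzyloxy)-1,3-phenylene]diacetate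
Conditions: HgCl2, MeOH/H2O (9:1), reflux
Reagents that add atoms: methanol (CO); water (O)
Why: Thiophilic HgCl2-assisted solvolysis of a ketene dithioacetal: protonation at the benzylic carbon gives a dithianylium ion that is captured by methanol and water while mercury removes the dithiol, so each arm should end as ArCH2CO2Me. Benzyl aryl ethers are inert to these conditions.

Step 5
Reactants: 6 dimethyl 2,2'-[2,4,6-tris(benzyloxy)-1,3-phenylene]diacetate
Product: 8 1,3,5-tris(benzyloxy)-2,4-bis[3-(triisopropylsilyloxy)prop-2-yn-1-yl]benzene, via dilithium bis(ynolate) 7 (not isolated)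
Conditions: CH2Br2, LiTMP, THF, −78 °C; LiHMDS; n-BuLi, −78 → 0 °C; TIPSOTf, −78 → 0 °C
Reagents that add atoms: dibromomethane (BrCBr); triisopropylsilyl trifluoromethanesulfonate (CC(C)[Si](OS(=O)(=O)C(F)(F)F)(C(C)C)C(C)C)
Why: Kowalski ester homologation stopped at the ynolate: the dibromomethyl carbenoid adds to each ester, the dibromo ketone enolate undergoes bromine–lithium exchange and 1,2-shift of the arylmethyl group to give 7, and the bulky silyl triflate silylates the ynolate on oxygen. The crowded, electron-rich aryl group lowers the acidity of the ArCH2 protons, which should favour carbonyl addition over enolisation.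

Step 6
Reactants: 9 propanoyl chloride; 10 ethoxyethyne
Product: 11 3-ethoxy-4-methylcyclobut-2-en-1-one (racemic)
Conditions: Et3N, Et2O/hexanes, 0 °C → rt
Reagents that add atoms: none
Why: Ketene–alkyne [2+2] cycloaddition of methylketene made in the flask by dehydrochlorination of 9; the unsubstituted, nucleophilic alkyne carbon of 10 bonds to the ketene carbonyl carbon, so the methyl group ends on the saturated ring carbon C4.

Step 7
Reactants: 11 3-ethoxy-4-methylcyclobut-2-en-1-one
Product: 12 3-hydroxy-2-methylcyclobut-2-en-1-one (enol form of 2-methylcyclobutane-1,3-dione)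
Conditions: 1 M aq. HCl, THF, 0 °C → rt
Reagents that add atoms: water (O)
Why: Acid hydrolysis of a vinylogous ester to the 1,3-dione, which should settle as the enol with the methyl group on the doubly bonded carbon; the stereocentre of 11 is erased here.

Step 8
Reactants: 12 3-hydroxy-2-methylcyclobut-2-en-1-one
Product: 13 3-methoxy-2-methylcyclobut-2-en-1-one
Conditions: TMSCHN2, PhMe/MeOH (4:1), 0 °C → rt
Reagents that add atoms: (trimethylsilyl)diazomethane (C[Si](C)(C)C=[N+]=[N-])
Why: O-Methylation of a strongly acidic enol (a vinylogous carboxylic acid) by diazomethane released from TMSCHN2 in methanol; the anion of 12 is symmetric about the methyl-bearing carbon, so both oxygens give the same enol ether and the methyl group now sits on the alkene carbon next to the carbonyl.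

Step 9
Reactants: 8 1,3,5-tris(benzyloxy)-2,4-bis[3-(triisopropylsilyloxy)prop-2-yn-1-yl]benzene; 13 3-methoxy-2-methylcyclobut-2-en-1-one
Product: 17 2,2'-{[2,4,6-tris(benzyloxy)-1,3-phenylene]bis(methylene)}bis[5-methoxy-4-methyl-3-(triisopropylsilyloxy)phenol], via bis(vinylcyclobutenone) 14 (not isolated), via bis(dienylketene) 15 (not isolated), via bis(cyclohexadienone) 16 (not isolated)
Conditions: 13 (3 equiv), PhMe, 110 °C, sealed tube; then K2CO3, MeOH, rt
Reagents that add atoms: none
Why: Proposed new method: the closest known reaction type is the thermal Danheiser benzannulation of 3-alkyl- or 3-arylcyclobutenones with silyloxyalkynes, here extended to a 3-alkoxycyclobutenone and run on two alkyne arms of one molecule. Heating should open 13 by 4π-electrocyclic cleavage of the C1–C4 bond to a (1-methoxyvinyl)ketene, which adds across each siloxyalkyne in a ketene–alkyne [2+2] step to give 14. A second 4π opening gives the dienylketene 15, and a 6π-electrocyclic closure that rejoins the ketene carbon to the methylene terminus closes each outer ring as dienone 16, which tautomerises to the phenol 17. Rings A and C are thus each closed by 6π electrocyclisation of a trienyl unit, and the four-membered rings formed on the way are opened again. The selectivity the step needs is the regiochemistry of the [2+2] event, and the polarised alkyne secures it: its carbon remote from oxygen is the nucleophile and bonds to the ketene carbonyl carbon, so the phenol carbon ends next to the bridge-bearing carbon, the silyl ether next to C-methyl and the methoxy group next to the one ring CH. No stereocentre is present in 17; the quaternary centres of 14 are lost on ring opening. The donor methoxy group is expected to raise the temperature of the first ring opening, which the excess of 13 and the sealed tube allow for. Any aryl ester formed from 17 and surplus ketene should be cleaved by the K2CO3/MeOH treatment, which the hindered aryl silyl ethers survive.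

Step 10
Reactants: 17 2,2'-{[2,4,6-tris(benzyloxy)-1,3-phenylene]bis(methylene)}bis[5-methoxy-4-methyl-3-(triisopropylsilyloxy)phenol]
Product: 18 2,2'-{[2,4,6-tris(benzyloxy)-1,3-phenylene]bis(methylene)}bis[6-iodo-5-methoxy-4-methyl-3-(triisopropylsilyloxy)phenol]
Conditions: I2 (2.1 equiv), NaHCO3, THF/H2O, 0 °C
Reagents that add atoms: iodine (II)
Why: Electrophilic aromatic iodination of a phenol under bicarbonate buffering: the only free position of each outer ring is ortho to the hydroxyl and para to the silyloxy group, while the fully etherified ring B should be far less reactive towards iodine without an activator.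

Step 11
Reactants: 18 2,2'-{[2,4,6-tris(benzyloxy)-1,3-phenylene]bis(methylene)}bis[6-iodo-5-methoxy-4-methyl-3-(triisopropylsilyloxy)phenol]
Product: 19 {[2,4,6-tris(benzyloxy)-1,3-phenylene]bis(methylene)}bis[6-iodo-5-methoxy-4-methyl-3-(triisopropylsilyloxy)-2,1-phenylene] dibutanoate
Conditions: n-PrCOCl, Et3N, DMAP (cat.), CH2Cl2, 0 °C → rt
Reagents that add atoms: butanoyl chloride (CCCC(=O)Cl)
Why: DMAP-catalysed O-acylation of the phenols; the ester places the butanoyl group one bond away from the iodinated carbon.

Step 12
Reactants: 19 {[2,4,6-tris(benzyloxy)-1,3-phenylene]bis(methylene)}bis[6-iodo-5-methoxy-4-methyl-3-(triisopropylsilyloxy)-2,1-phenylene] dibutanoate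
Product: 21 1,1'-{[2,4,6-tris(benzyloxy)-1,3-phenylene]bis[methylene(2-hydroxy-6-methoxy-5-methyl-4-(triisopropylsilyloxy)-3,1-phenylene)]}bis(butan-1-one), via bis(aryllithium) 20 (not isolated)
Conditions: t-BuLi (4.2 equiv), THF, −95 → −78 °C; then aq. NH4Cl
Reagents that add atoms: none
Why: Halogen–lithium exchange-triggered anionic Fries rearrangement: iodine–lithium exchange at −95 °C should outrun addition to the ester, and the aryllithium 20 takes the neighbouring acyl group by an intramolecular 1,3 O-to-C shift to give a chelated lithium phenoxide ketone that resists further attack. Because the transfer is intramolecular the butanoyl group cannot reach ring B.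

Step 13
Reactants: 21 1,1'-{[2,4,6-tris(benzyloxy)-1,3-phenylene]bis[methylene(2-hydroxy-6-methoxy-5-methyl-4-(triisopropylsilyloxy)-3,1-phenylene)]}bis(butan-1-one)
Product: 22 1,1'-{[2,4,6-tris(benzyloxy)-1,3-phenylene]bis[methylene(2,4-dihydroxy-6-methoxy-5-methyl-3,1-phenylene)]}bis(butan-1-one)
Conditions: Bu4NF, AcOH, THF, 0 °C → rt
Reagents that add atoms: none
Why: Fluoride cleavage of the aryl silyl ethers, buffered with acetic acid; benzyl ethers and ketones are untouched and no stereocentre is yet present.

Step 14
Reactants: 22 1,1'-{[2,4,6-tris(benzyloxy)-1,3-phenylene]bis[methylene(2,4-dihydroxy-6-methoxy-5-methyl-3,1-phenylene)]}bis(butan-1-one); 23 (S)-2-methylbutanoic acid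
Product: 24 (2S)-1-[2,4,6-tris(benzyloxy)-3,5-bis(3-butanoyl-2,6-dihydroxy-4-methoxy-5-methylbenzyl)phenyl]-2-methylbutan-1-one
Conditions: (CF3CO)2O, H3PO4 (cat.), CH2Cl2, 0 °C → rt; then K2CO3, MeOH, 0 °C
Reagents that add atoms: none
Why: Friedel–Crafts acylation through the mixed carboxylic–trifluoroacetic anhydride: ring B carries the only unsubstituted carbon on an electron-rich ring, activated by three benzyloxy groups, so the site is fixed. The stereocentre is not formed here but carried in from 23 with its S configuration, and it meets no base stronger than cold K2CO3/MeOH, which only cleaves aryl esters formed at the phenols. Benzyl aryl ethers should be stable to the mixed anhydride at room temperature.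

Step 15
Reactants: 24 (2S)-1-[2,4,6-tris(benzyloxy)-3,5-bis(3-butanoyl-2,6-dihydroxy-4-methoxy-5-methylbenzyl)phenyl]-2-methylbutan-1-one
Product: 25 Agrimol B, (2S)-1-[3,5-bis(3-butanoyl-2,6-dihydroxy-4-methoxy-5-methylbenzyl)-2,4,6-trihydroxyphenyl]-2-methylbutan-1-one
Conditions: H2 (1 atm), Pd/C, EtOAc/MeOH, rt
Reagents that add atoms: none
Why: Hydrogenolysis of the three benzyl aryl ethers under neutral conditions; the hydrogen-bonded, electron-rich aryl ketones should not be reduced at one atmosphere, and the α-stereocentre meets neither acid nor base.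

## Compound list

1 | phloroglucinol (benzene-1,3,5-triol) | Oc1cc(O)cc(O)c1 | starting material
2 | N,N'-[(2,4,6-trihydroxy-1,3-phenylene)dimethanylylidene]bis(N-methylmethanaminium) dichloride | C[N+](C)=Cc1c(O)cc(O)c(C=[N+](C)C)c1O.[Cl-].[Cl-] | intermediate (not isolated)
3 | 2,4,6-trihydroxybenzene-1,3-dicarbaldehyde | O=Cc1c(O)cc(O)c(C=O)c1O | intermediate
4 | 2,4,6-tris(benzyloxy)benzene-1,3-dicarbaldehyde | O=Cc1c(OCc2ccccc2)cc(OCc2ccccc2)c(C=O)c1OCc1ccccc1 | intermediate
5 | 2,2'-{[2,4,6-tris(benzyloxy)-1,3-phenylene]dimethanylylidene}bis(1,3-dithiane) | S1CCCSC1=Cc1c(OCc2ccccc2)cc(OCc2ccccc2)c(C=C2SCCCS2)c1OCc1ccccc1 | intermediate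
6 | dimethyl 2,2'-[2,4,6-tris(benzyloxy)-1,3-phenylene]diacetate | COC(=O)Cc1c(OCc2ccccc2)cc(OCc2ccccc2)c(CC(=O)OC)c1OCc1ccccc1 | intermediate
7 | dilithium 3,3'-[2,4,6-tris(benzyloxy)-1,3-phenylene]bis(prop-1-yn-1-olate) | [Li]OC#CCc1c(OCc2ccccc2)cc(OCc2ccccc2)c(CC#CO[Li])c1OCc1ccccc1 | intermediate (not isolated)
8 | 1,3,5-tris(benzyloxy)-2,4-bis[3-(triisopropylsilyloxy)prop-2-yn-1-yl]benzene | CC(C)[Si](OC#CCc1c(OCc2ccccc2)cc(OCc3ccccc3)c(CC#CO[Si](C(C)C)(C(C)C)C(C)C)c1OCc4ccccc4)(C(C)C)C(C)C | intermediate
9 | propanoyl chloride | CCC(=O)Cl | starting material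
10 | ethoxyethyne | CCOC#C | starting material
11 | 3-ethoxy-4-methylcyclobut-2-en-1-one (racemic) | CCOC1=CC(=O)C1C | intermediate
12 | 3-hydroxy-2-methylcyclobut-2-en-1-one (enol form of 2-methylcyclobutane-1,3-dione) | CC1=C(O)CC1=O | intermediate
13 | 3-methoxy-2-methylcyclobut-2-en-1-one | COC1=C(C)C(=O)C1 | intermediate
14 | 2,2'-{[2,4,6-tris(benzyloxy)-1,3-phenylene]bis(methylene)}bis[4-(1-methoxyethenyl)-4-methyl-3-(triisopropylsilyloxy)cyclobut-2-en-1-one] (mixture of stereoisomers at the two quaternary carbons) | C=C(OC)C1(C)C(=O)C(Cc2c(OCc3ccccc3)cc(OCc3ccccc3)c(CC3=C(O[Si](C(C)C)(C(C)C)C(C)C)C(C)(C(OC)=C)C3=O)c2OCc2ccccc2)=C1O[Si](C(C)C)(C(C)C)C(C)C | intermediate (not isolated)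
15 | 2,2'-{[2,4,6-tris(benzyloxy)-1,3-phenylene]bis(methylene)}bis[(3E)-5-methoxy-4-methyl-3-(triisopropylsilyloxy)hexa-1,3,5-trien-1-one] (ketene and methoxyvinyl termini cis) | C=C(OC)/C(C)=C(O[Si](C(C)C)(C(C)C)C(C)C)\C(=C=O)Cc1c(OCc2ccccc2)cc(OCc2ccccc2)c(CC(=C=O)/C(O[Si](C(C)C)(C(C)C)C(C)C)=C(C)\C(OC)=C)c1OCc1ccccc1 | intermediate (not isolated)
16 | 2,2'-{[2,4,6-tris(benzyloxy)-1,3-phenylene]bis(methylene)}bis[5-methoxy-4-methyl-3-(triisopropylsilyloxy)cyclohexa-2,4-dien-1-one] | O=C1CC(OC)=C(C)C(O[Si](C(C)C)(C(C)C)C(C)C)=C1Cc1c(OCc2ccccc2)cc(OCc2ccccc2)c(CC2=C(O[Si](C(C)C)(C(C)C)C(C)C)C(C)=C(OC)CC2=O)c1OCc1ccccc1 | intermediate (not isolated)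
17 | 2,2'-{[2,4,6-tris(benzyloxy)-1,3-phenylene]bis(methylene)}bis[5-methoxy-4-methyl-3-(triisopropylsilyloxy)phenol] | Oc1cc(OC)c(C)c(O[Si](C(C)C)(C(C)C)C(C)C)c1Cc2c(OCc3ccccc3)cc(OCc4ccccc4)c(Cc5c(O)cc(OC)c(C)c5O[Si](C(C)C)(C(C)C)C(C)C)c2OCc6ccccc6 | intermediate
18 | 2,2'-{[2,4,6-tris(benzyloxy)-1,3-phenylene]bis(methylene)}bis[6-iodo-5-methoxy-4-methyl-3-(triisopropylsilyloxy)phenol] | Oc1c(I)c(OC)c(C)c(O[Si](C(C)C)(C(C)C)C(C)C)c1Cc1c(OCc2ccccc2)cc(OCc2ccccc2)c(Cc2c(O)c(I)c(OC)c(C)c2O[Si](C(C)C)(C(C)C)C(C)C)c1OCc1ccccc1 | intermediate
19 | {[2,4,6-tris(benzyloxy)-1,3-phenylene]bis(methylene)}bis[6-iodo-5-methoxy-4-methyl-3-(triisopropylsilyloxy)-2,1-phenylene] dibutanoate | CCCC(=O)Oc1c(I)c(OC)c(C)c(O[Si](C(C)C)(C(C)C)C(C)C)c1Cc1c(OCc2ccccc2)cc(OCc2ccccc2)c(Cc2c(OC(=O)CCC)c(I)c(OC)c(C)c2O[Si](C(C)C)(C(C)C)C(C)C)c1OCc1ccccc1 | intermediate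
20 | 6,6'-dilithio analogue of 19 (lithium in place of each iodine) | CCCC(=O)Oc1c([Li])c(OC)c(C)c(O[Si](C(C)C)(C(C)C)C(C)C)c1Cc1c(OCc2ccccc2)cc(OCc2ccccc2)c(Cc2c(OC(=O)CCC)c([Li])c(OC)c(C)c2O[Si](C(C)C)(C(C)C)C(C)C)c1OCc1ccccc1 | intermediate (not isolated)
21 | 1,1'-{[2,4,6-tris(benzyloxy)-1,3-phenylene]bis[methylene(2-hydroxy-6-methoxy-5-methyl-4-(triisopropylsilyloxy)-3,1-phenylene)]}bis(butan-1-one) | CCCC(=O)c1c(O)c(Cc2c(OCc3ccccc3)cc(OCc3ccccc3)c(Cc3c(O)c(C(=O)CCC)c(OC)c(C)c3O[Si](C(C)C)(C(C)C)C(C)C)c2OCc2ccccc2)c(O[Si](C(C)C)(C(C)C)C(C)C)c(C)c1OC | intermediate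
22 | 1,1'-{[2,4,6-tris(benzyloxy)-1,3-phenylene]bis[methylene(2,4-dihydroxy-6-methoxy-5-methyl-3,1-phenylene)]}bis(butan-1-one) | CCCC(=O)c1c(O)c(Cc2c(OCc3ccccc3)cc(OCc3ccccc3)c(Cc3c(O)c(C(=O)CCC)c(OC)c(C)c3O)c2OCc2ccccc2)c(O)c(C)c1OC | intermediate
23 | (S)-2-methylbutanoic acid | OC(=O)[C@@H](C)CC | starting material
24 | (2S)-1-[2,4,6-tris(benzyloxy)-3,5-bis(3-butanoyl-2,6-dihydroxy-4-methoxy-5-methylbenzyl)phenyl]-2-methylbutan-1-one | CCCC(=O)c1c(O)c(Cc2c(OCc3ccccc3)c(C(=O)[C@@H](C)CC)c(OCc3ccccc3)c(Cc3c(O)c(C(=O)CCC)c(OC)c(C)c3O)c2OCc2ccccc2)c(O)c(C)c1OC | intermediate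
25 | Agrimol B, (2S)-1-[3,5-bis(3-butanoyl-2,6-dihydroxy-4-methoxy-5-methylbenzyl)-2,4,6-trihydroxyphenyl]-2-methylbutan-1-one | CCCC(=O)c1c(O)c(Cc2c(O)c(Cc3c(O)c(C)c(OC)c(C(=O)CCC)c3O)c(O)c(C(=O)[C@@H](C)CC)c2O)c(O)c(C)c1OC | target

## Step count and least certain steps

Total: 15 steps. Longest linear sequence: 12 steps (steps 1–5 and 9–15, from 1). The cyclobutenone branch (steps 6–8) adds three.

**Step 9 (key step, the one carrying the new-method label).** The donor-substituted cyclobutenone may open too slowly, so that the siloxyalkyne arms are lost first by silyl migration to a silylketene or by adventitious hydrolysis. One arm may react while the second lags. The vinylketene may also be consumed by dimerisation or by acylation of the first-formed phenol. Fallback by known chemistry, setting out from 4 and returning at 22: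
- NaBH4 reduction of 4 should give [2,4,6-tris(benzyloxy)-1,3-phenylene]dimethanol F1.
- The outer ring is made separately. Friedel–Crafts acylation of commercial 2-methylbenzene-1,3,5-triol F2 with butanoyl chloride and AlCl3 should give 1-(2,4,6-trihydroxy-3-methylphenyl)butan-1-one F3.
- Benzylation with two equivalents of benzyl bromide and K2CO3 is expected to spare the chelated hydroxyl flanked by methyl and acyl, giving 1-[4,6-bis(benzyloxy)-2-hydroxy-3-methylphenyl]butan-1-one F4. An isomeric dibenzyl ether would have to be removed.
- Forcing methylation (MeI, K2CO3, DMF) would give 1-[4,6-bis(benzyloxy)-2-methoxy-3-methylphenyl]butan-1-one F5, and hydrogenolysis would give 1-(4,6-dihydroxy-2-methoxy-3-methylphenyl)butan-1-one F6 (the same compound as A3).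
- Acid-catalysed Friedel–Crafts benzylation of an excess of F6, at its single free ring position, with the doubly benzylic diol F1 should then give 22 with both bridges and both butanoyl groups in place.

**Step 5.** The carbenoid base may enolise the arylacetic esters in place of adding to the carbonyl, the rearrangement may stop at one arm, or the ynolate may be silylated on carbon. Fallback, setting out from 6 and returning at 7 (then 8 as in step 5):
- i-Bu2AlH at −78 °C should give 2,2'-[2,4,6-tris(benzyloxy)-1,3-phenylene]diacetaldehyde F7.
- Corey–Fuchs olefination (CBr4, PPh3) would give 1,3,5-tris(benzyloxy)-2,4-bis(3,3-dibromoprop-2-en-1-yl)benzene F8.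
- n-BuLi would give dilithium 3,3'-[2,4,6-tris(benzyloxy)-1,3-phenylene]bis(prop-1-yn-1-ide) F9.
- Oxidation of F9 with LiOOt-Bu gives the ynolate 7, which is silylated with TIPSOTf.

**Step 12 (with steps 10 and 11).** Iodination may lose site selectivity and touch ring B, the aryllithium may be protonated before the acyl shift, or the alkyllithium may add to the ester. Fallback, setting out from 17 and returning at 21:
- Phenol-specific ortho-formylation (MgCl2, Et3N, paraformaldehyde, MeCN, reflux) should give 3,3'-{[2,4,6-tris(benzyloxy)-1,3-phenylene]bis(methylene)}bis[2-hydroxy-6-methoxy-5-methyl-4-(triisopropylsilyloxy)benzaldehyde] F10.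
- Excess n-PrMgBr would give 2,2'-{[2,4,6-tris(benzyloxy)-1,3-phenylene]bis(methylene)}bis[6-(1-hydroxybutyl)-5-methoxy-4-methyl-3-(triisopropylsilyloxy)phenol] F11 as a mixture of diastereomers.
- MnO2 oxidation of the benzylic carbinols gives 21.

**Step 14.** Substitution at the ring B carbon flanked by two benzyloxy groups may be slow, so that acyl transfer to the phenols dominates. Reversible ketene or enol formation from the mixed anhydride in the acidic medium may also erode the configuration. Fallback, setting out from 22 and returning at 25:
- Hydrogenolysis of 22 first should give 1,1'-{(2,4,6-trihydroxy-1,3-phenylene)bis[methylene(2,4-dihydroxy-6-methoxy-5-methyl-3,1-phenylene)]}bis(butan-1-one) F12, in which ring B is a free and unhindered phloroglucinol.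
- Acid 23 is converted with oxalyl chloride into (2S)-2-methylbutanoyl chloride F13.
- Friedel–Crafts acylation of F12 with F13 and AlCl3 in nitrobenzene at 0 °C then gives 25 directly. The price is exposure of the free polyphenol and its bridges to a Lewis acid.

## Further compounds

F1 | step 9 | [2,4,6-tris(benzyloxy)-1,3-phenylene]dimethanol | OCc1c(OCc2ccccc2)cc(OCc2ccccc2)c(CO)c1OCc1ccccc1
F2 | step 9 | 2-methylbenzene-1,3,5-triol | Cc1c(O)cc(O)cc1O
F3 | step 9 | 1-(2,4,6-trihydroxy-3-methylphenyl)butan-1-one | CCCC(=O)c1c(O)cc(O)c(C)c1O
F4 | step 9 | 1-[4,6-bis(benzyloxy)-2-hydroxy-3-methylphenyl]butan-1-one | CCCC(=O)c1c(OCc2ccccc2)cc(OCc2ccccc2)c(C)c1O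
F5 | step 9 | 1-[4,6-bis(benzyloxy)-2-methoxy-3-methylphenyl]butan-1-one | CCCC(=O)c1c(OCc2ccccc2)cc(OCc2ccccc2)c(C)c1OC
F6 | step 9 | 1-(4,6-dihydroxy-2-methoxy-3-methylphenyl)butan-1-one | CCCC(=O)c1c(O)cc(O)c(C)c1OC
F7 | step 5 | 2,2'-[2,4,6-tris(benzyloxy)-1,3-phenylene]diacetaldehyde | O=CCc1c(OCc2ccccc2)cc(OCc2ccccc2)c(CC=O)c1OCc1ccccc1
F8 | step 5 | 1,3,5-tris(benzyloxy)-2,4-bis(3,3-dibromoprop-2-en-1-yl)benzene | BrC(Br)=CCc1c(OCc2ccccc2)cc(OCc2ccccc2)c(CC=C(Br)Br)c1OCc1ccccc1
F9 | step 5 | dilithium 3,3'-[2,4,6-tris(benzyloxy)-1,3-phenylene]bis(prop-1-yn-1-ide) | [Li]C#CCc1c(OCc2ccccc2)cc(OCc2ccccc2)c(CC#C[Li])c1OCc1ccccc1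
F10 | step 12 | 3,3'-{[2,4,6-tris(benzyloxy)-1,3-phenylene]bis(methylene)}bis[2-hydroxy-6-methoxy-5-methyl-4-(triisopropylsilyloxy)benzaldehyde] | O=Cc1c(O)c(Cc2c(OCc3ccccc3)cc(OCc3ccccc3)c(Cc3c(O)c(C=O)c(OC)c(C)c3O[Si](C(C)C)(C(C)C)C(C)C)c2OCc2ccccc2)c(O[Si](C(C)C)(C(C)C)C(C)C)c(C)c1OC
F11 | step 12 | 2,2'-{[2,4,6-tris(benzyloxy)-1,3-phenylene]bis(methylene)}bis[6-(1-hydroxybutyl)-5-methoxy-4-methyl-3-(triisopropylsilyloxy)phenol] (mixture of diastereomers) | CCCC(O)c1c(O)c(Cc2c(OCc3ccccc3)cc(OCc3ccccc3)c(Cc3c(O)c(C(O)CCC)c(OC)c(C)c3O[Si](C(C)C)(C(C)C)C(C)C)c2OCc2ccccc2)c(O[Si](C(C)C)(C(C)C)C(C)C)c(C)c1OC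
F12 | step 14 | 1,1'-{(2,4,6-trihydroxy-1,3-phenylene)bis[methylene(2,4-dihydroxy-6-methoxy-5-methyl-3,1-phenylene)]}bis(butan-1-one) | CCCC(=O)c1c(O)c(Cc2c(O)cc(O)c(Cc3c(O)c(C(=O)CCC)c(OC)c(C)c3O)c2O)c(O)c(C)c1OC
F13 | step 14 | (2S)-2-methylbutanoyl chloride | ClC(=O)[C@@H](C)CC
A1 | alternative 1 | methyl 3-butanoyl-2,6-dihydroxy-4-methoxy-5-methylbenzoate | COC(=O)c1c(O)c(C(=O)CCC)c(OC)c(C)c1O
A2 | alternative 2 | (2S)-2-methyl-1-(2,4,6-trihydroxyphenyl)butan-1-one | Oc1cc(O)c(C(=O)[C@@H](C)CC)c(O)c1
A3 | alternative 3 | 1-(4,6-dihydroxy-2-methoxy-3-methylphenyl)butan-1-one | CCCC(=O)c1c(O)cc(O)c(C)c1OC
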